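(All runs come from a simulation with constants of no real substance; scatter was added.)

I had two questions on this flask, and I followed both through how low the left-handed substrate had to fall beside the right-handed substrate.

| flask | left-handed substrate | right-handed substrate | gas | free catalyst | added ligand | remark | time |
|---|---|---|---|---|---|---|---|
| Sunday's | 0.050 M | 0.050 M | 3.3 mM (held) | 0.067 mM | 56 µM | run made earlier |  |
| Tuesday's | 0.050 M | 0.050 M | 3.3 mM (held) | 0.15 mM | 56 µM | run made earlier |  |
| Thursday's | 0.050 M | 0.050 M | 3.3 mM (held) | 0.10 mM | 110 µM | run made earlier |  |
| flask | 0.050 M | 0.050 M | 3.3 mM (held) | 0.10 mM | 56 µM |  | 40 h |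

| run | time / h | right-handed substrate / % | left-handed substrate / % |
|---|---|---|---|
| Sunday's | 3.00 | 48.6 | 25.7 |
| Sunday's | 6.00 | 49.9 | 9.7 |
| Sunday's | 10.0 | 47.5 | 1.4 |
| Sunday's | 15.0 | 48.9 | 0 |
| Sunday's | 20.0 | 46.0 | 0.7 |
| Sunday's | 25.0 | 45.8 | 0 |
| Tuesday's | 2.00 | 49.0 | 30.5 |
| Tuesday's | 3.00 | 50.3 | 22.0 |
| Tuesday's | 4.00 | 48.6 | 11.6 |
| Tuesday's | 6.00 | 49.6 | 0.3 |
| Tuesday's | 10.0 | 43.1 | 0 |
| Tuesday's | 15.0 | 43.1 | 0.5 |
| Tuesday's | 25.0 | 40.6 | 0.5 |
| Thursday's | 5.00 | 48.4 | 11.9 |
| Thursday's | 10.0 | 47.1 | 0 |
| Thursday's | 15.0 | 47.3 | 0.9 |
| Thursday's | 20.0 | 45.8 | 1.7 |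
| Thursday's | 25.0 | 44.3 | 0 |

(each reading ± 1 percentage point)

- whether the excess of right-handed substrate over left-handed substrate among what is left of the two reaches 90% by 40 h (no / yes)
- the highest excess of right-handed substrate over left-handed substrate among what is left of the two up to 40 h

- free catalyst is single-handed; left-handed substrate and right-handed substrate are mirror images of each other, charged as a racemate, each of them at the stated concentration
- the earlier runs were read with a standard deviation of 1 percentage point
- at the start none of the gas is in solution

For an excess e, the left-handed substrate may stand at one minus e over one plus e of the right-handed substrate. At 90% that gave 5.26%, and I called this share ρ, the crossing ratio. With the right-handed substrate near its charged fraction 0.5 of the two together, the left-handed substrate had to reach 2.63%.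

My ladder had two rungs. The first was the fall of the left-handed substrate. Sunday's slope from 3.00 h to 6.00 h, held from the start, covered the fall from the charge to that level in 8.88 h, and Tuesday's slope from 2.00 h to 4.00 h, held the same way, covered it in 5.01 h. Both runs had the flask's ligand charge, so I interpolated the rate to 0.10 mM of free catalyst and reckoned 6.80 h for the flask.

The second rung was the drift of the right-handed substrate. Tuesday's late slope, held steady, needed 105 h to consume what stood at 6.00 h. That is far longer than my crossing time, so I expected the flask to pass ρ with the right-handed substrate still near its charge.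

The forecast answered yes, with a top excess of 99.9%, and stated: “The 90% excess is passed at about 8 h”. On that time it differed from my 6.80 h.

The flask answered yes, with a top excess of >99.9%.

    reagent + free catalyst + left-handed substrate → free catalyst + left-handed product (k = 2000 M⁻² s⁻¹)
    reagent + free catalyst + right-handed substrate → free catalyst + right-handed product (k = 19.0 M⁻² s⁻¹)
    reagent + free catalyst → spent catalyst (k = 0.0110 M⁻¹ s⁻¹)
    free catalyst + added ligand ⇌ idle complex, settled at all times (K = 28000 M⁻¹)
    gas ⇌ reagent, rate k5*(csat - [reagent]) (kL = 9.40 × 10⁻⁴ s⁻¹)

The excess reached 90% at 6.78 h, with the right-handed substrate at 48.6%, so ρ put the left-handed substrate at 2.56%. The left-handed step, with a rate constant 105 times that of the right-handed step (the selectivity factor), took 50.0% of the two substrates together charged, and the left-handed substrate stood at 0% by 20.0 h. The right-handed step ran on, leaving 42.9% at 40.0 h. The left-handed substrate also fell below 5.26% of the right-handed substrate in a further flask with twice the left-handed charge and all other amounts as they are, whose excess at the end of the run stood at >99.9%.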